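(The readings were computed on assumed constants, and the scatter is random.)

1. At the earliest readings the runs already stand where they end: Tuesday's starting material reads 75.2% at 0.625 d and 76.4% at 5.00 d, each with a scatter of 1 percentage point. So I ask what the stopped state depends on, not how fast it comes.

| setting | Tuesday's | Sunday's | Thursday's | flask |
|---|---|---|---|---|
| starting material | 0.15 M | 0.22 M | 0.30 M | 0.30 M |
| reagent | 0.60 equiv | 0.60 equiv | 0.30 equiv | 0.600 equiv |
| protic impurity | 6 mM | 6 mM | 6 mM | 6.00 mM |
| remark | run made earlier | run made earlier | run made earlier |  |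
| time |  |  |  | 5.0 d |

| run | time / d | starting material / % | product / % | adduct / % |
|---|---|---|---|---|
| Tuesday's | 0.625 | 75.2 | 4.8 | 15.3 |
| Tuesday's | 1.25 | 76.0 | 6.4 | 14.8 |
| Tuesday's | 2.00 | 74.8 | 5.9 | 15.6 |
| Tuesday's | 3.00 | 76.7 | 8.9 | 15.1 |
| Tuesday's | 4.00 | 76.4 | 5.8 | 14.0 |
| Tuesday's | 5.00 | 76.4 | 6.5 | 14.2 |
| Sunday's | 0.625 | 73.3 | 7.4 | 18.7 |
| Sunday's | 1.25 | 72.5 | 5.8 | 17.3 |
| Sunday's | 2.00 | 72.5 | 7.5 | 18.3 |
| Sunday's | 3.00 | 74.6 | 8.3 | 15.7 |
| Sunday's | 4.00 | 72.7 | 7.4 | 15.2 |
| Sunday's | 5.00 | 72.8 | 5.5 | 18.0 |
| Thursday's | 0.417 | 83.7 | 5.1 | 11.4 |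
| Thursday's | 0.833 | 83.6 | 4.6 | 12.2 |
| Thursday's | 1.25 | 81.7 | 5.2 | 10.7 |
| Thursday's | 2.50 | 82.2 | 5.9 | 10.0 |
| Thursday's | 5.00 | 82.5 | 4.0 | 13.2 |

(each reading ± 1 percentage point)

* the state of affairs at 5.0 d: stopped, and by what, or still going (forward and back rates have come level / the reagent has run out first / it is still moving / all of the starting material has reacted)
* part of the starting material gone at 5.0 d
* the product standing at 5.0 d, as a percentage of the starting material charged
* the adduct standing at 5.0 d, as a percentage of the starting material charged

- the reaction counts as stopped when no species that holds the starting material changes by six tenths of a point or more over the second half of the time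

2. My first guess is that the reagent ran out. But in Thursday's run, counting one reagent per adduct or product, 45.1% of the reagent is left on average. That looks like a balance.

3. So I test a balance on the run means. Tuesday's, Sunday's and Thursday's runs give 4.80 /M, 4.20 /M and 4.90 /M. I carry their mean 4.63 /M, the binding quotient, an apparent equilibrium constant: c(adduct) plus c(product), over c(starting material) times c(free reagent).

4. The objection is that the balance of starting material falls short. Sunday's means leave 6.05 mM unaccounted, near the 6 mM of protic impurity. Thursday's leave 2.40 mM, and at this scatter I can't separate the two. The gap lies in starting material, so I take the impurity's charge off the starting material, as a small correction.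

5. For the flask I solve c(bound) = Q·(c(starting material) − c(bound))·(c(reagent) − c(bound)). Without the correction c(bound) is 89.0 mM; with it, 87.9 mM. Conversion then counts bound plus impurity: 31.3%. The pooled product-to-adduct ratio, 0.421, splits the bound part into 8.68% product and 20.6% adduct.

6. The forecast says: forward and back rates have come level, conversion 31.7%, product 8.8%, adduct 20.9%. Its ground: “Conversion rises with more reagent, so this looks like an equilibrium.” My conversion lies 0.40 points below its figure.

7. The flask gives: forward and back rates have come level, conversion 30.8%, product 8.65%, adduct 20.1%.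

    adduct ⇌ product (K = 0.430, k = 6.97 × 10⁻⁵ /s)
    starting material + protic impurity → quenched substrate (k = 0.0483 /M/s)
    starting material + reagent ⇌ adduct (K = 3.10 /M, k = 0.00240 /M/s)

This flask holds 28.8% as adduct plus product, where 4.63 /M gave 29.3%, and it keeps 52% of its reagent at 5.00 d; waiting longer changes nothing. For the flask with 2.40 equiv of reagent, 4.63 /M gives 207 mM bound and conversion 71.0%; that flask stands at 70.2%. The main reason this flask's product stops where it does is the return of product to adduct: with that return struck out, its product stands at 60.0% instead of 8.65%.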